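The amounts charged repeat from flask to flask, and the capture agent is what moves, so I first ask whether it matters.

| setting | dawn | winter | Friday's | Saturday's | Thursday's | Tuesday's | Wednesday's |
|---|---|---|---|---|---|---|---|
| substrate | 0.37 M | 0.37 M | 0.37 M | 0.37 M | 0.37 M | 0.37 M | 0.37 M |
| first nucleophile | 0.444 M | 0.444 M | 0.444 M | 0.444 M | 0.444 M | 0.444 M | 0.444 M |
| second nucleophile | 0.37 M | 0.37 M | 0.370 M | 0.370 M | 0.370 M | 0.370 M | 0.370 M |
| capture agent | 0.0080 M | 0.65 M | 0.00600 M | 0.0200 M | 0.0600 M | 0.150 M | 0.500 M |
| remark | run made earlier | run made earlier |  |  |  |  |  |
| time |  |  | 2.0 h | 2.0 h | 2.0 h | 2.0 h | 2.0 h |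

| dawn: time / min | dawn: target / % | winter: time / min | winter: target / % |
|---|---|---|---|
| 4.00 | 10 | 4.00 | 8 |
| 12.0 | 27 | 12.0 | 25 |
| 20.0 | 38 | 20.0 | 33 |
| 30.0 | 46 | 30.0 | 48 |
| 50.0 | 58 | 50.0 | 57 |
| 60.0 | 62 | 60.0 | 58 |

(each reading ± 2 percentage points)

- amount of target at the end, in percent of the substrate charged for Friday's, Saturday's, Thursday's, Tuesday's, Wednesday's, in this order
- how that number moves from the first to the last of them (rises, then falls / hardly changes / falls all the way / rises all the way / falls, then rises)

- "hardly changes" means that all values lie within two and a half points (for a concentration: within two and a half percent of the largest)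

The dawn and winter runs differ 81.2-fold in capture agent, yet at 20.0 min they stand 5 percentage points apart with a scatter of 2 points on each reading, so I pool them and draw one curve. It starts with 10% and 8% after 4.00 min, and I guess that it is first-order in the substrate, which means that the gap to the final level shrinks by the same factor in equal times. The pooled target is 47.0% at 30.0 min and 60.0% at 60.0 min, so the second stretch gains 27.7% of what the first gained, and that is the factor per stretch. That makes 16.2 min my reading of the halving time, the time in which the gap to the level shrinks by a factor of 2, and it puts my reading of the level at 65.0%, both with the scatter of the readings in them. The reading at 12.0 min played no part in this, and the curve gives 26.1% there against 27% and 25%. The asked 2.0 h is 7.42 halving times, which leaves 0.585% of the rise undone on this curve, so the knee lies far behind and I commit to 64.6% in each flask.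

The forecast gives 69% for each flask, so its row hardly changes, on the ground that “Neither a trace nor an excess alters the rate or yield”. My figure is lower than that, though the flat shape is the same.

The flasks give 61.2%, 61.2%, 61.2%, 61.0% and 60.6%, so the row hardly changes, as the forecast said, below its 69% and below my 64.6%.

substrate → open intermediate (k = 8.60 × 10⁻⁴ s⁻¹); first nucleophile + open intermediate → target (k = 0.0220 M⁻¹ s⁻¹); second nucleophile + open intermediate → other capture product (k = 0.0150 M⁻¹ s⁻¹); open intermediate + capture agent → trapped intermediate (k = 2.50 × 10⁻⁴ M⁻¹ s⁻¹) With 7.42 halving times behind it, Friday's flask has 0.585% of its rise to come on my reckoning, and its target stands at 61.4% at 20.0 h; Wednesday's, with 0.20% of its substrate left at the end, stands at 60.7% at 20.0 h. In Friday's flask the main reason why the target stops short of the substrate charged is the step from second nucleophile and open intermediate to other capture product: taken away, the target there reaches 99.6% instead of 61.2%.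

The readings are simulated for an exercise; the scatter is artificial.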